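The data were computed with made-up constants; noise was put on by code.

- Start from late times. At 25.0 h, Tuesday's flask reads 66% starting material and Saturday's reads 69%. That gap of 3 percentage points stands against a scatter of 2.1 points on a difference of readings, although partner went from 0.97 equiv to 2.4 equiv.

| setting | Tuesday's | Saturday's | elm | larch |
|---|---|---|---|---|
| starting material | 26 mM | 26 mM | 26 mM | 26 mM |
| partner | 0.97 equiv | 2.4 equiv | 0.800 equiv | 2.00 equiv |
| free catalyst | 0.5 mol% | 0.5 mol% | 0.5 mol% | 0.5 mol% |
| second catalyst | 0.05 mol% | 0.05 mol% | 0.05 mol% | 0.05 mol% |
| remark | run made earlier | run made earlier |  |  |
| time |  |  | 25 h | 25 h |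

| run | time / h | intermediate / % | isomer of the product / % | starting material / % | target / % |
|---|---|---|---|---|---|
| Tuesday's | 2.00 | 5 | 3 | 97 | 0 |
| Tuesday's | 3.00 | 6 | 2 | 97 | 0 |
| Tuesday's | 6.00 | 11 | 0 | 91 | 0 |
| Tuesday's | 10.0 | 11 | 0 | 86 | 2 |
| Tuesday's | 15.0 | 20 | 3 | 78 | 3 |
| Tuesday's | 25.0 | 29 | 4 | 66 | 7 |
| Saturday's | 1.50 | 2 | 0 | 99 | 3 |
| Saturday's | 5.00 | 7 | 2 | 91 | 3 |
| Saturday's | 8.00 | 9 | 1 | 85 | 1 |
| Saturday's | 15.0 | 14 | 1 | 78 | 7 |
| Saturday's | 20.0 | 17 | 0 | 72 | 13 |
| Saturday's | 25.0 | 17 | 1 | 69 | 15 |

(scatter of a reading: 1.5 percentage points)

- which of these there is most of at the end, counted by the starting material in it, elm (isomer of the product / intermediate / starting material / target)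
- which of these there is most of at the end, counted by the starting material in it, larch (isomer of the product / intermediate / starting material / target)
- amount of the one of these that there is most of at the end, in percent of the starting material charged, elm
- amount of the one of these that there is most of at the end, in percent of the starting material charged, larch

- the analysis behind the earlier runs scatters by 1.5 percentage points, standard deviation

- Follow one molecule of starting material. Each hour it either stays or leaves, and if that chance is steady, ln(charged/left)/time gives a pseudo-first-order constant. The mean of the two readings of what is left gives 0.0157 /h.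
- The second way counts what has arrived: intermediate, target and isomer of the product. Their sums in the two flasks give 0.0182 /h, which is higher, so the two ways part.
- Which one cheats? The sum of 3 readings carries a scatter of 2.6 points. The column of the isomer of the product also looks suspect: Tuesday's flask reads 3% of it at 2.00 h beside 0% target, and with a scatter of 1.5 points such a reading may be noise.
- Strike that column and the count gives 0.0166 /h, in line with the first way.
- So carry the leaving rate, the chance per hour that one molecule of starting material leaves, c(starting material) falling exponentially with it: 0.0162 /h.
- With the gap above showing no clear effect of partner, my reckoning gives elm and larch the same 66.7% at 25 h.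
- The forecast names starting material for elm at 67% and starting material for larch at 68%, holding that “the first step is essentially independent of partner”.
- Elm ends at 65.5% and larch at 65.5%, with starting material the largest share in both. In larch, the falling back of target to intermediate makes no difference to this number.

    starting material + free catalyst → free catalyst + intermediate (k = 130 /M/h)
    partner + second catalyst + intermediate ⇌ second catalyst + target (K = 82.0 /M, k = 81000 /M²/h)
    target ⇌ isomer of the product (K = 0.950, k = 0.0110 /h)

- The leaving step runs on free catalyst, which stands at 100% of its charge at the end of larch, and at a held loading in mol% c(free catalyst) grows with the charge of starting material. Scaled to 100 mM of starting material from 26 mM, the leaving rate becomes 0.0623 /h, which leaves 21.1% at 25 h. A flask like larch but charged with 100 mM of starting material holds 19.7% starting material at that time.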